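I compare two rates. In north, the flask asked about, target gains as starting material is used and drains at a rate of its own, so its top stands where the two cross.

- north: starting material 0.20 mM; partner 1.05 equiv; catalyst 3.1 mol%; the very flask that is asked about, followed so far
- flask: starting material 0.20 mM; partner 1.05 equiv; catalyst 3.1 mol%; time 20 min

north run (percent of the starting material charged)

| time / min | target / % | starting material / % |
|---|---|---|
| 0.500 | 28.4 | 52.2 |
| 1.00 | 37.0 | 35.6 |
| 2.00 | 38.7 | 23.0 |
| 4.00 | 33.5 | 17.3 |

(standard deviation of a reading: 1 percentage point)

1. time, not beyond 20 min, at which the flask holds most target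
2. the amount of target, in percent of the starting material charged, at that time

The fastest rung is the filling. By 0.500 min about half of the starting material is used, and target stands at 59.4% of what was used. I read that as target's share of the use, with the scatter of the readings in it.

The next rung is the crossing. From 2.00 min to 4.00 min that share of the use should add target, yet target falls, so the drain is the gain plus the fall: 0.0429 min⁻¹ of the charge. I treat this drain rate as constant, a zero-order loss. The gain is 0.0749 min⁻¹ between 1.00 min and 2.00 min, above the drain, and 0.0169 min⁻¹ afterwards, below it, so I put the top near 2.00 min, with a height near the 38.7% read there.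

The slowest rung is the emptying. At this drain, with no gain counted, the target read at 2.00 min, 38.7% of the charge, is gone in 9.01 min, sooner than 20 min, so I look for the top early and not near the end.

The forecast gives 1.7 min and 39.5%, a time earlier than mine, holding that “the sharp early rise and slower later decline skew the true maximum earlier”.

The flask gives 1.85 min and 39.7%.

    starting material + partner → uncatalysed product (k = 21.0 M⁻¹ s⁻¹)
    partner + catalyst + target → catalyst + over-reaction product (k = 1.60 × 10⁷ M⁻² s⁻¹)
    starting material + partner ⇌ target (K = 5600 M⁻¹, k = 110 M⁻¹ s⁻¹)
    starting material + partner ⇌ isomer of the product (K = 7.60 × 10⁵ M⁻¹, k = 21.0 M⁻¹ s⁻¹)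
    target + catalyst ⇌ isomer of the product + catalyst, rate k5*[catalyst]*[target] forward; the back reaction follows from the equilibrium constant (k = 4600 M⁻¹ s⁻¹)
    crystals ⇌ target, rate k6*(cs6 - [target]) while solid is left; crystals form when [target] > cs6 (solubility = 0.00540 mM, k = 0.700 s⁻¹)

The top is broad: the flask holds 39.3% at 1.48 min and 39.2% at 2.31 min, a stretch containing the forecast's time and mine. Draining from the best at the carried rate, with no gain counted, leaves 4.68% at 10.0 min, and the flask holds 4.81%. Carried over unchanged to the flask charged with 2.60 equiv of partner, though its charge differs, the rate takes that flask's best, 52.6%, away in 12.3 min, and at 20.0 min that flask holds 0.174%.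

The earlier runs and the new flask come from a simulation with constants of no real substance, and the scatter is random.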